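**Plan**

1. Retrosynthesis: the two ester C–O bonds (C11 acetate, C8 propanoate) are cut first, then the two C11–CH3 bonds (back to a methyl ester on C7), and last the seven-membered ring at C6–C7 and C9–C10.
2. Enabling feature (guaiane numbering: C1 ring-fusion CH, C2 CH2, C3 ketone, C4=C5 the ring-A alkene, C6 CH2, C7 bearing C11, C8 bearing the propanoate oxygen, C9 CH2, C10 bearing methyl): C7–C8–C9 is an oxygenated three-carbon unit, and its neighbours C6 and C10 are the two ends of an s-cis diene exocyclic to ring A.
3. Forward: ring A comes from 2-methylcyclopentane-1,3-dione (vinylogous ester, ethylidene at C1, methylidene at C5). The seven-membered ring is then closed in one operation by carbenoid cyclopropanation of C5=C6 and Cope rearrangement with a 2-siloxyvinyl diazoacetate made from methyl acetoacetate. Hydrolysis, reduction, methyl addition, re-oxidation and two acylations finish the route.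
4. Stereochemistry: C10 from the chiral catalyst Rh2(R-PTAD)4 and the E-ethylidene through the boat Cope transition state. C1 by thermodynamic γ-protonation (C1–C2 bond trans to the C10 methyl, H-1 on the methyl face). C7 and C8 together by chelation-controlled hydride reduction of the configurationally labile β-keto ester from the face opposite the C10 methyl.

Key step: step 7

Assumption: Rh2(R-PTAD)4 is taken to give the 10S series drawn; the sense of induction on this 1,1-disubstituted methylidene must be confirmed on the first run, and Rh2(S-PTAD)4 replaces it if the sense is opposite.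

**Route**

Step 1
Reactants: 1 2-methylcyclopentane-1,3-dione
Product: 2 3-isobutoxy-2-methylcyclopent-2-en-1-one
Conditions: iBuOH, TsOH·H2O (cat.), PhMe, reflux, Dean–Stark
Reagents that add atoms: 2-methylpropan-1-ol, CC(C)CO
Why: Acid-catalysed enol etherification of the symmetric cyclic 1,3-dione with azeotropic removal of water gives the vinylogous ester, the only possible regioisomer.

Step 2
Reactants: 2 3-isobutoxy-2-methylcyclopent-2-en-1-one; 3 acetaldehyde
Product: 4 5-(1-hydroxyethyl)-3-isobutoxy-2-methylcyclopent-2-en-1-one (racemic, both diastereomers)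
Conditions: LiN(iPr)2, THF, −78 °C; then CH3CHO, −78 °C; aq. NH4Cl
Reagents that add atoms: none
Why: LiN(iPr)2 deprotonates the vinylogous ester kinetically at the α' methylene (the Stork–Danheiser mode of enolate formation) and the enolate undergoes aldol addition to acetaldehyde; the two new stereocentres do not matter because both are removed in step 3.

Step 3
Reactants: 4 5-(1-hydroxyethyl)-3-isobutoxy-2-methylcyclopent-2-en-1-one
Product: 6 (E)-5-ethylidene-3-isobutoxy-2-methylcyclopent-2-en-1-one, via aldol mesylate 5 (not isolated)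
Conditions: MsCl, Et3N, CH2Cl2, 0 °C; then DBU, 0 °C to rt
Reagents that add atoms: none
Why: Mesylation followed by DBU-induced E1cB elimination completes the aldol condensation and should give the thermodynamically preferred E-alkylidene ketone, with the methyl group pointing away from the carbonyl group.

Step 4
Reactants: 6 (E)-5-ethylidene-3-isobutoxy-2-methylcyclopent-2-en-1-one
Product: 7 (E)-4-ethylidene-1-isobutoxy-2-methyl-3-methylidenecyclopent-1-ene
Conditions: Cp2Ti(μ-CH2)(μ-Cl)AlMe2, pyridine (cat.), THF/PhMe, −40 to 0 °C; aq. NaOH; filtration through basic Al2O3; used at once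
Reagents that add atoms: Tebbe reagent Cp2Ti(μ-CH2)(μ-Cl)AlMe2, C[Al-]1(C)C[Ti](C2C=CC=C2)(C2C=CC=C2)[Cl+]1
Why: Tebbe olefination: Cp2Ti=CH2 adds to the carbonyl group by [2+2] cycloaddition and the oxatitanacyclobutane cycloreverts to the methylidene compound, a non-basic methylenation known for enolisable ketones, enones and esters, so the weakly electrophilic vinylogous ester carbonyl should react without enolisation and without change of the ethylidene geometry.

Step 5
Reactants: 8 methyl acetoacetate
Product: 9 methyl 2-diazo-3-oxobutanoate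
Conditions: 4-acetamidobenzenesulfonyl azide, Et3N, MeCN, 0 °C to rt
Reagents that add atoms: 4-acetamidobenzenesulfonyl azide, CC(=O)Nc1ccc(cc1)S(=O)(=O)N=[N+]=[N-]
Why: Regitz diazo transfer from the sulfonyl azide to the doubly activated methylene of the β-keto ester.

Step 6
Reactants: 9 methyl 2-diazo-3-oxobutanoate
Product: 10 methyl 3-(tert-butyldimethylsilyloxy)-2-diazobut-3-enoate
Conditions: TBSOTf, Et3N, CH2Cl2, 0 °C
Reagents that add atoms: tert-butyldimethylsilyl trifluoromethanesulfonate, CC(C)(C)[Si](C)(C)OS(=O)(=O)C(F)(F)F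
Why: Soft enolisation with Et3N and O-silylation by TBSOTf gives the 2-siloxyvinyl diazoacetate; the diazo carbon has no hydrogen, so only the methyl side can enolise.

Step 7
Reactants: 7 (E)-4-ethylidene-1-isobutoxy-2-methyl-3-methylidenecyclopent-1-ene; 10 methyl 3-(tert-butyldimethylsilyloxy)-2-diazobut-3-enoate
Product: 12 methyl (8S)-6-[(tert-butyldimethylsilyl)oxy]-3,8-dimethyl-2-(2-methylpropoxy)-1,4,7,8-tetrahydroazulene-5-carboxylate, via spiro divinylcyclopropane 11 (not isolated)
Conditions: Rh2(R-PTAD)4 [dirhodium tetrakis((R)-(1-adamantyl)(N-phthalimido)acetate)] (1 mol %), hexanes, −26 °C, slow addition of 10 (1.5 equiv) over 3 h, then rt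
Reagents that add atoms: none
Why: Loss of N2 from 10 on the catalyst (a dimer of divalent rhodium) gives an electrophilic donor/acceptor vinylcarbenoid whose carbene carbon (future C7) adds to the terminal C5=C6 methylidene of 7 in a concerted, asynchronous [2+1] closure of the three-membered ring, giving spiro cyclopropane 11 with the siloxyvinyl group on the side of the ethylidene-bearing carbon C1. In 11 ring A holds the C1=C10 bond next to the breaking C5–C7 bond in the endo geometry, so the cis-divinylcyclopropane should undergo a strain-driven [3,3] sigmatropic (Cope) shift through a boat transition state at or below room temperature, forming C9–C10 as C5–C7 breaks; with the C6–C7 bond from the cyclopropanation this closes the seven-membered ring as a formal (4+3) cycloaddition. The closest known reaction type is the enantioselective tandem cyclopropanation/Cope rearrangement of 2-siloxyvinyl diazoacetates with acyclic and cyclic 1,3-dienes under Rh2(S-PTAD)4. The only new stereocentre, C10, is fixed by two elements: the chiral carboxylate ligands decide on which face of the ring-A plane the carbenoid carbon is attached, and the E geometry of the ethylidene (hydrogen inside, methyl outside in the boat) turns that face into the S configuration when C9 bonds to C10 from the same face. The step needs site selectivity for the methylidene and a cis relation between the siloxyvinyl group and C1: donor/acceptor carbenoids cyclopropanate only the unhindered, most nucleophilic 1,1-disubstituted terminus (the trisubstituted ethylidene and the tetrasubstituted enol ether are too hindered), and the C4 methyl group on the other flank of C5 should steer the bulky siloxyvinyl group to the ethylidene side. A non-polar solvent and slow addition are chosen to disfavour a stepwise zwitterionic addition to the electron-rich dienol ether.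

Step 8
Reactants: 12 methyl (8S)-6-[(tert-butyldimethylsilyl)oxy]-3,8-dimethyl-2-(2-methylpropoxy)-1,4,7,8-tetrahydroazulene-5-carboxylate
Product: 13 methyl (8S,8aR)-3,8-dimethyl-2,6-dioxo-1,2,4,5,6,7,8,8a-octahydroazulene-5-carboxylate (C5 epimers of the azulene numbering, guaiane C7, in equilibrium with the enol)
Conditions: 2 M aq. HCl, THF, 0 °C to 40 °C
Reagents that add atoms: water, O
Why: Aqueous acid cleaves the silyl enol ether to the β-keto ester and hydrolyses the alkoxycyclopentadiene (a dienol ether) by γ-protonation at C1 to the conjugated cyclopentenone; under the same acid C1 should equilibrate through the dienol (the known γ-epimerisation of conjugated enones) to the more stable epimer with the C1–C2 bond trans to the pseudo-equatorial C10 methyl, that is with H-1 on the methyl face as in the target, while C7 stays labile.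

Step 9
Reactants: 13 methyl (8S,8aR)-3,8-dimethyl-2,6-dioxo-1,2,4,5,6,7,8,8a-octahydroazulene-5-carboxylate
Product: 14 methyl (5S,6R,8S,8aR)-2,6-dihydroxy-3,8-dimethyl-1,2,4,5,6,7,8,8a-octahydroazulene-5-carboxylate (both C2 carbinol epimers; ester, 6-OH, 8-CH3 and 8a-H on one face)
Conditions: Zn(BH4)2 (excess), Et2O/CH2Cl2, −20 °C to rt; aq. NH4Cl
Reagents that add atoms: none
Why: Zn(BH4)2 reduction of an α-substituted β-keto ester is chelation-controlled and syn-selective, which in a ring means the cis hydroxy ester; because C7 epimerises through the enol (dynamic kinetic resolution), the material should be funnelled through the chelate in which hydride reaches C8 from the face opposite the C10 methyl and on the side of H-7, placing the C8 hydroxyl and the C7 ester on the methyl face, and the enone carbonyl is reduced 1,2 in the same pot to an allylic alcohol whose configuration does not matter.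

Step 10
Reactants: 14 methyl (5S,6R,8S,8aR)-2,6-dihydroxy-3,8-dimethyl-1,2,4,5,6,7,8,8a-octahydroazulene-5-carboxylate
Product: 15 (5S,6R,8S,8aR)-5-(2-hydroxypropan-2-yl)-3,8-dimethyl-1,2,4,5,6,7,8,8a-octahydroazulene-2,6-diol (both C2 epimers)
Conditions: MeMgBr (6 equiv), THF, 0 °C to rt; aq. NH4Cl
Reagents that add atoms: methylmagnesium bromide, C[Mg]Br
Why: Excess MeMgBr first deprotonates the two hydroxyl groups and then adds twice to the methyl ester (Grignard addition via the methyl ketone) to build the C11 tertiary carbinol; the C7 configuration should be retained because carbonyl addition outruns enolisation of the alkoxide-bearing ester.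

Step 11
Reactants: 15 (5S,6R,8S,8aR)-5-(2-hydroxypropan-2-yl)-3,8-dimethyl-1,2,4,5,6,7,8,8a-octahydroazulene-2,6-diol
Product: 16 (5S,6R,8S,8aR)-6-hydroxy-5-(2-hydroxypropan-2-yl)-3,8-dimethyl-4,5,6,7,8,8a-hexahydroazulen-2(1H)-one
Conditions: activated MnO2 (excess), CH2Cl2, rt
Reagents that add atoms: none
Why: Activated MnO2 oxidises only the allylic C3 alcohol, so both carbinol epimers converge on the conjugated enone while the secondary C8 and tertiary C11 hydroxyls are untouched.

Step 12
Reactants: 16 (5S,6R,8S,8aR)-6-hydroxy-5-(2-hydroxypropan-2-yl)-3,8-dimethyl-4,5,6,7,8,8a-hexahydroazulen-2(1H)-one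
Product: 17 (5S,6R,8S,8aR)-5-(2-hydroxypropan-2-yl)-3,8-dimethyl-2-oxo-1,2,4,5,6,7,8,8a-octahydroazulen-6-yl propanoate
Conditions: (EtCO)2O, pyridine, DMAP (cat.), CH2Cl2, 0 °C to rt
Reagents that add atoms: propanoic anhydride, CCC(=O)OC(=O)CC
Why: DMAP-catalysed acylation with the anhydride discriminates the secondary C8 hydroxyl from the hindered tertiary C11 hydroxyl.

Step 13
Reactants: 17 (5S,6R,8S,8aR)-5-(2-hydroxypropan-2-yl)-3,8-dimethyl-2-oxo-1,2,4,5,6,7,8,8a-octahydroazulen-6-yl propanoate
Product: 18 (5S,6R,8S,8aR)-5-(2-acetoxypropan-2-yl)-3,8-dimethyl-2-oxo-1,2,4,5,6,7,8,8a-octahydroazulen-6-yl propanoate (CNP0288556.1)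
Conditions: Ac2O (excess), DMAP (2 equiv), Et3N, CH2Cl2, 40 °C
Reagents that add atoms: acetic anhydride, CC(=O)OC(C)=O
Why: Acetylation of the tertiary alcohol through the N-acetyl-DMAP cation (Steglich-type acyl transfer, known for tertiary alcohols) in a basic medium, which avoids ionisation of the tertiary carbinol and acid-mediated 1,3-acyl migration.

**Compound list**

1 | 2-methylcyclopentane-1,3-dione | CC1C(=O)CCC1=O | starting material
2 | 3-isobutoxy-2-methylcyclopent-2-en-1-one | CC1=C(OCC(C)C)CCC1=O | intermediate
3 | acetaldehyde | CC=O | starting material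
4 | 5-(1-hydroxyethyl)-3-isobutoxy-2-methylcyclopent-2-en-1-one (racemic diastereomer mixture) | CC(O)C1CC(OCC(C)C)=C(C)C1=O | intermediate
5 | 1-(4-isobutoxy-3-methyl-2-oxocyclopent-3-en-1-yl)ethyl methanesulfonate (not isolated) | CC(OS(C)(=O)=O)C1CC(OCC(C)C)=C(C)C1=O | intermediate
6 | (E)-5-ethylidene-3-isobutoxy-2-methylcyclopent-2-en-1-one | C/C=C1\CC(OCC(C)C)=C(C)C1=O | intermediate
7 | (E)-4-ethylidene-1-isobutoxy-2-methyl-3-methylidenecyclopent-1-ene | C=C1C(C)=C(OCC(C)C)C\C1=C/C | intermediate
8 | methyl acetoacetate | COC(=O)CC(C)=O | starting material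
9 | methyl 2-diazo-3-oxobutanoate | COC(=O)C(=[N+]=[N-])C(C)=O | intermediate
10 | methyl 3-(tert-butyldimethylsilyloxy)-2-diazobut-3-enoate | C=C(O[Si](C)(C)C(C)(C)C)C(=[N+]=[N-])C(=O)OC | intermediate
11 | methyl (E)-1-[1-(tert-butyldimethylsilyloxy)ethenyl]-7-ethylidene-4-methyl-5-(2-methylpropoxy)spiro[2.4]hept-4-ene-1-carboxylate, siloxyvinyl group cis to the ethylidene-bearing ring carbon (not isolated) | COC(=O)[C@@]1(C(=C)O[Si](C)(C)C(C)(C)C)C[C@@]12C(C)=C(OCC(C)C)C\C2=C/C | intermediate
12 | methyl (8S)-6-[(tert-butyldimethylsilyl)oxy]-3,8-dimethyl-2-(2-methylpropoxy)-1,4,7,8-tetrahydroazulene-5-carboxylate | COC(=O)C1=C(O[Si](C)(C)C(C)(C)C)C[C@H](C)C2=C(C1)C(C)=C(OCC(C)C)C2 | intermediate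
13 | methyl (8S,8aR)-3,8-dimethyl-2,6-dioxo-1,2,4,5,6,7,8,8a-octahydroazulene-5-carboxylate (labile at the ester-bearing carbon) | O=C1C[C@H](C)[C@H]2CC(=O)C(C)=C2CC1C(=O)OC | intermediate
14 | methyl (5S,6R,8S,8aR)-2,6-dihydroxy-3,8-dimethyl-1,2,4,5,6,7,8,8a-octahydroazulene-5-carboxylate (both C2 carbinol epimers) | O[C@@H]1C[C@H](C)[C@H]2CC(O)C(C)=C2C[C@@H]1C(=O)OC | intermediate
15 | (5S,6R,8S,8aR)-5-(2-hydroxypropan-2-yl)-3,8-dimethyl-1,2,4,5,6,7,8,8a-octahydroazulene-2,6-diol (both C2 carbinol epimers) | O[C@@H]1C[C@H](C)[C@H]2CC(O)C(C)=C2C[C@@H]1C(C)(C)O | intermediate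
16 | (5S,6R,8S,8aR)-6-hydroxy-5-(2-hydroxypropan-2-yl)-3,8-dimethyl-4,5,6,7,8,8a-hexahydroazulen-2(1H)-one | O[C@@H]1C[C@H](C)[C@H]2CC(=O)C(C)=C2C[C@@H]1C(C)(C)O | intermediate
17 | (5S,6R,8S,8aR)-5-(2-hydroxypropan-2-yl)-3,8-dimethyl-2-oxo-1,2,4,5,6,7,8,8a-octahydroazulen-6-yl propanoate | CCC(=O)O[C@@H]1C[C@H](C)[C@H]2CC(=O)C(C)=C2C[C@@H]1C(C)(C)O | intermediate
18 | (5S,6R,8S,8aR)-5-(2-acetoxypropan-2-yl)-3,8-dimethyl-2-oxo-1,2,4,5,6,7,8,8a-octahydroazulen-6-yl propanoate | CCC(=O)O[C@@H]1C[C@H](C)[C@H]2CC(=O)C(C)=C2C[C@@H]1C(C)(C)OC(C)=O | target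

**Step count and risks**

Total: 13 steps. Longest linear sequence: 11 steps (steps 1–4 and 7–13, from 2-methylcyclopentane-1,3-dione); the diazo partner (steps 5 and 6) joins at step 7.

Most likely to fail, step 7: enantioface discrimination at the 1,1-disubstituted methylidene may be weak, and configuration may be partly lost when the spiro cyclopropane reopens by homolysis of the doubly stabilised C5–C7 bond or when addition turns stepwise. The fallback moves the source of enantiopurity from the catalyst to a late enzymatic resolution. It sets out from 7 and 10, which are combined under achiral Rh2(O2CCMe3)4 in hexanes. This tandem reaction is known and should give 12 together with its mirror image ent-12 F2, formed through ent-11 F1. Steps 8 to 11 are then run unchanged on the racemate, passing ent-13 F3, ent-14 F4 and ent-15 F5, and give 16 together with ent-16 F6. The enantiomers are separated by lipase-catalysed kinetic resolution with vinyl propanoate (immobilised Candida antarctica lipase B or Burkholderia cepacia lipase, MTBE, 35 °C), a known way to resolve secondary alcohols. The empirical size rule for lipases (large group C7 with the carbinol side chain, medium group the C9 methylene) predicts faster acylation of the 8R alcohol 16. The resolution should therefore deliver 17 directly, and the route is rejoined at 17; unreacted ent-16 F6 is removed by chromatography.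

Second, step 9: facial discrimination at C8 may be insufficient and the two C7 epimers may not be funnelled completely, which would give diastereomeric hydroxy esters. The fallback replaces substrate control by catalyst control. It sets out from 13, which is reduced by a ketoreductase chosen from a commercial panel (NADP cofactor recycled with propan-2-ol, phosphate buffer pH 7 with DMSO, 30 °C). Enzymatic dynamic reduction of cyclic 2-alkoxycarbonyl ketones to cis hydroxy esters is known. It should give methyl (5S,6R,8S,8aR)-6-hydroxy-3,8-dimethyl-2-oxo-1,2,4,5,6,7,8,8a-octahydroazulene-5-carboxylate F7 with the enone untouched. Luche reduction (NaBH4, CeCl3·7H2O, MeOH, −20 °C) of the enone carbonyl then rejoins the route at 14.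

Third, step 4: the cross-conjugated alkoxy triene may isomerise to fulvene-type isomers or oligomerise under the Lewis-acidic aluminium by-product, and the dienone may be enolised instead of methylenated. The fallback is a two-stage Peterson olefination, free of aluminium. It sets out from 6, to which Me3SiCH2Li with anhydrous CeCl3 (THF, −78 °C) should add 1,2 to give (E)-5-ethylidene-3-isobutoxy-2-methyl-1-[(trimethylsilyl)methyl]cyclopent-2-en-1-ol F8. KH (THF, 0 °C) then effects syn elimination, and the route is rejoined at 7.

**Further compounds**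

F1 | step 7 | ent-11, mirror image of spiro divinylcyclopropane 11 | COC(=O)[C@]1(C(=C)O[Si](C)(C)C(C)(C)C)C[C@]12C(C)=C(OCC(C)C)C\C2=C/C
F2 | step 7 | ent-12, methyl (8R)-6-[(tert-butyldimethylsilyl)oxy]-3,8-dimethyl-2-(2-methylpropoxy)-1,4,7,8-tetrahydroazulene-5-carboxylate | COC(=O)C1=C(O[Si](C)(C)C(C)(C)C)C[C@@H](C)C2=C(C1)C(C)=C(OCC(C)C)C2
F3 | step 7 | ent-13, methyl (8R,8aS)-3,8-dimethyl-2,6-dioxo-1,2,4,5,6,7,8,8a-octahydroazulene-5-carboxylate | O=C1C[C@@H](C)[C@@H]2CC(=O)C(C)=C2CC1C(=O)OC
F4 | step 7 | ent-14, methyl (5R,6S,8R,8aS)-2,6-dihydroxy-3,8-dimethyl-1,2,4,5,6,7,8,8a-octahydroazulene-5-carboxylate | O[C@H]1C[C@@H](C)[C@@H]2CC(O)C(C)=C2C[C@H]1C(=O)OC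
F5 | step 7 | ent-15, (5R,6S,8R,8aS)-5-(2-hydroxypropan-2-yl)-3,8-dimethyl-1,2,4,5,6,7,8,8a-octahydroazulene-2,6-diol | O[C@H]1C[C@@H](C)[C@@H]2CC(O)C(C)=C2C[C@H]1C(C)(C)O
F6 | step 7 | ent-16, (5R,6S,8R,8aS)-6-hydroxy-5-(2-hydroxypropan-2-yl)-3,8-dimethyl-4,5,6,7,8,8a-hexahydroazulen-2(1H)-one | O[C@H]1C[C@@H](C)[C@@H]2CC(=O)C(C)=C2C[C@H]1C(C)(C)O
F7 | step 9 | methyl (5S,6R,8S,8aR)-6-hydroxy-3,8-dimethyl-2-oxo-1,2,4,5,6,7,8,8a-octahydroazulene-5-carboxylate | O[C@@H]1C[C@H](C)[C@H]2CC(=O)C(C)=C2C[C@@H]1C(=O)OC
F8 | step 4 | (E)-5-ethylidene-3-isobutoxy-2-methyl-1-[(trimethylsilyl)methyl]cyclopent-2-en-1-ol | C/C=C1\CC(OCC(C)C)=C(C)C1(O)C[Si](C)(C)C
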